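**Retrosynthetic overview**
1. The (3S) centre is set last: the racemic isoflavanone is flattened to its 4-silyloxy-2H-chromene and reprotonated at C3 by a chiral Brønsted acid.
2. The strategy rests on ring A (C4a, C5, C6, C7, C8, C8a), an acylphloroglucinol with the prenyl group on C6 between the 5- and 7-oxygens and the third oxygen being the ether O1 on C8a. It is cut at C4a–C5: C5–C8 come from a 5-prenyl-1,3-dioxin-4-one (masked acylketene) hung on a 3-aryl-2,3-dihydropyran-4-one that already holds O1–C8a.
3. The dihydropyranone (ring C) comes from cyclodehydration of a δ-hydroxy-β-diketone, made by Claisen acylation of the keto-dioxinone dianion with the Weinreb amide of an O-silyl tropic acid carrying ring B.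
4. Ring B is bought as 4-bromo-3-methoxyphenol and elaborated by iodination and two Negishi couplings. The dioxinone is prenylated at C5 by Negishi coupling and acetylated at its methyl group. One batch of prenylzinc bromide serves both prenylations.
5. Ring order: B (bought), C (step 13), A (step 14); the stereocentre follows in step 17.

Key step: step 14

Assumption: the enantiomer of the thiophosphoramide catalyst of step 17 is chosen to deliver the proton to the face of the enol ether that gives (3S); the first run shows which one that is.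
Abbreviations: prenyl = 3-methylbut-2-en-1-yl; Ar = 4-methoxy-2-(methoxymethoxy)-5-(3-methylbut-2-en-1-yl)phenyl; isoflavanone numbering (O1, C2, C3, C4, C4a, C5–C8, C8a) is used for ring atoms throughout.

**Route**

Step 1
Reactants: 1 2,2,6-trimethyl-4H-1,3-dioxin-4-one
Product: 2 5-iodo-2,2,6-trimethyl-4H-1,3-dioxin-4-one
Conditions: N-iodosuccinimide, AcOH, rt, dark
Reagents that add atoms: N-iodosuccinimide, O=C1CCC(=O)N1I
Why: Electrophilic iodination at C5, the nucleophilic α-carbon of the enol-ether double bond and the only ring position that can react, as known for halogenation of dioxinones with N-halosuccinimides.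

Step 2
Reactants: 3 1-bromo-3-methylbut-2-ene (prenyl bromide)
Product: 4 (3-methylbut-2-en-1-yl)zinc bromide (prenylzinc bromide), kept as a titrated stock solution in THF
Conditions: Zn dust, LiCl, THF, slow addition of 3 at 0 °C → rt; decanted from excess Zn, titrated with I2, stored under argon at 4 °C
Reagents that add atoms: zinc, [Zn]
Why: Direct oxidative insertion of zinc into the allylic C–Br bond, accelerated by LiCl, which also keeps the allylic zinc halide in solution and stable for weeks under argon, so that one batch made with slow addition at 0 °C (to suppress Wurtz homocoupling) supplies both steps 3 and 8.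

Step 3
Reactants: 2 5-iodo-2,2,6-trimethyl-4H-1,3-dioxin-4-one; 4 prenylzinc bromide
Product: 5 2,2,6-trimethyl-5-(3-methylbut-2-en-1-yl)-4H-1,3-dioxin-4-one
Conditions: 4 (1.3 equiv, THF solution), Pd(OAc)2 (2 mol %), CPhos (4 mol %), THF, rt
Reagents that add atoms: none
Why: Negishi cross-coupling of a vinyl iodide with an allylic zinc halide, in which the CPhos ligand should give the linear (prenyl, not 1,1-dimethylallyl) product, and room temperature keeps the dioxinone below its cycloreversion temperature.

Step 4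
Reactants: 5 2,2,6-trimethyl-5-(3-methylbut-2-en-1-yl)-4H-1,3-dioxin-4-one
Product: 6 2,2-dimethyl-5-(3-methylbut-2-en-1-yl)-6-(2-oxopropyl)-4H-1,3-dioxin-4-one
Conditions: 5 (2 equiv), LiN(SiMe3)2 (2 equiv), THF, −78 °C; AcCl (1 equiv), −78 °C; aq. NH4Cl
Reagents that add atoms: acetyl chloride, CC(=O)Cl
Why: Vinylogous Claisen acylation: the lithium dienolate formed by deprotonation of the C6 methyl group is C-acylated at its γ-carbon, C5 being blocked by the prenyl group, and the second equivalent of dienolate takes up the acidity of the product (excess 5 is recovered).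

Step 5
Reactants: 7 4-bromo-3-methoxyphenol
Product: 8 4-bromo-2-iodo-5-methoxyphenol
Conditions: N-iodosuccinimide, TsOH·H2O (10 mol %), MeCN, 0 °C → rt
Reagents that add atoms: N-iodosuccinimide, O=C1CCC(=O)N1I
Why: Electrophilic aromatic iodination at the position ortho to OH and para to OMe, which is less hindered than the position between the two oxygens, the other para position being blocked by bromine.

Step 6
Reactants: 8 4-bromo-2-iodo-5-methoxyphenol
Product: 9 1-bromo-5-iodo-2-methoxy-4-(methoxymethoxy)benzene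
Conditions: MOMCl, i-Pr2NEt, CH2Cl2, 0 °C → rt
Reagents that add atoms: chloromethyl methyl ether, COCCl
Why: O-alkylation of the phenol gives a MOM ether that withstands the organometallic, basic and thermal steps until its removal in step 15.

Step 7
Reactants: 9 1-bromo-5-iodo-2-methoxy-4-(methoxymethoxy)benzene; 10 ethyl bromoacetate
Product: 12 ethyl 2-[5-bromo-4-methoxy-2-(methoxymethoxy)phenyl]acetate, via Reformatsky reagent 11 (not isolated)
Conditions: 10, Zn (Me3SiCl-activated), THF, rt; then 9, Pd(PPh3)4 (5 mol %), THF, 50 °C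
Reagents that add atoms: none
Why: Palladium-catalysed arylation of a Reformatsky reagent (Negishi type), in which zerovalent palladium inserts into the C–I bond much faster than into the C–Br bond, so only the iodide next to the MOM ether should be replaced.

Step 8
Reactants: 12 ethyl 2-[5-bromo-4-methoxy-2-(methoxymethoxy)phenyl]acetate; 4 prenylzinc bromide
Product: 13 ethyl 2-[4-methoxy-2-(methoxymethoxy)-5-(3-methylbut-2-en-1-yl)phenyl]acetate (Ar–CH2–CO2Et)
Conditions: 4 (1.3 equiv, THF solution), Pd(OAc)2 (2 mol %), CPhos (4 mol %), THF, rt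
Reagents that add atoms: none
Why: The same linear-selective Negishi prenylation, now at the aryl bromide, the ester being inert to the allylic zinc reagent at room temperature.

Step 9
Reactants: 13 ethyl 2-Ar-acetate
Product: 14 ethyl (RS)-3-hydroxy-2-Ar-propanoate (racemic tropate ester)
Conditions: LiN(i-Pr)2, THF, −78 °C; CH2O (gas, from cracked paraformaldehyde), −78 °C; AcOH, −78 °C
Reagents that add atoms: formaldehyde, C=O
Why: Aldol addition of the ester lithium enolate to monomeric formaldehyde with a cold acidic quench avoids double addition and dehydration; the new centre is formed racemic on purpose because C3 is set in step 17.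

Step 10
Reactants: 14 ethyl (RS)-3-hydroxy-2-Ar-propanoate
Product: 15 ethyl (RS)-3-(tert-butyldimethylsilyloxy)-2-Ar-propanoate
Conditions: TBSCl, imidazole, CH2Cl2, rt
Reagents that add atoms: tert-butyldimethylsilyl chloride, CC(C)(C)[Si](C)(C)Cl
Why: Standard silylation of a primary alcohol.

Step 11
Reactants: 15 ethyl (RS)-3-(tert-butyldimethylsilyloxy)-2-Ar-propanoate
Product: 16 (RS)-3-(tert-butyldimethylsilyloxy)-N-methoxy-N-methyl-2-Ar-propanamide
Conditions: MeNHOMe·HCl, AlMe3, CH2Cl2, 0 °C → rt; aq. KNaC4H4O6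
Reagents that add atoms: N,O-dimethylhydroxylamine hydrochloride, CNOC.Cl
Why: Weinreb aminolysis of the ester by the aluminium amide is Lewis-acid driven and only weakly basic, so the acidic benzylic α-hydrogen is not removed and the β-silyloxy group is not eliminated.

Step 12
Reactants: 6 2,2-dimethyl-5-prenyl-6-(2-oxopropyl)-4H-1,3-dioxin-4-one; 16 (RS)-3-(tert-butyldimethylsilyloxy)-N-methoxy-N-methyl-2-Ar-propanamide
Product: 17 (RS)-6-[6-(tert-butyldimethylsilyloxy)-2,4-dioxo-5-Ar-hexyl]-2,2-dimethyl-5-(3-methylbut-2-en-1-yl)-4H-1,3-dioxin-4-one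
Conditions: 6 (2 equiv), LiN(i-Pr)2 (4 equiv), THF, −78 °C; then 16 (1 equiv), −78 → −40 °C; AcOH, −78 °C
Reagents that add atoms: none
Why: Claisen-type acylation of the 1,3-dianion of the keto-dioxinone at its more reactive terminal carbon by the Weinreb amide, whose chelated tetrahedral adduct prevents over-addition, while the low temperature limits α-deprotonation of the amide.

Step 13
Reactants: 17 (RS)-6-[6-(tert-butyldimethylsilyloxy)-2,4-dioxo-5-Ar-hexyl]-2,2-dimethyl-5-prenyl-4H-1,3-dioxin-4-one
Product: 19 (RS)-3-Ar-6-{[2,2-dimethyl-5-(3-methylbut-2-en-1-yl)-4-oxo-4H-1,3-dioxin-6-yl]methyl}-2,3-dihydro-4H-pyran-4-one, via hydroxy diketone 18 (not isolated)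
Conditions: HF·pyridine, THF/pyridine, 0 °C → rt; then TsOH·H2O (5 mol %), 4 Å molecular sieves, CH2Cl2, rt
Reagents that add atoms: none
Why: Fluoride desilylation frees the primary alcohol, which adds to the ketone δ to it (the only closure that gives a six-membered ring) and loses water under catalytic acid, the known cyclodehydration of δ-hydroxy-β-diketones to 2,3-dihydropyran-4-ones; the aryl MOM ether, the prenyl groups and the dioxinone tolerate these conditions.

Step 14
Reactants: 19 (RS)-3-Ar-6-{[2,2-dimethyl-5-prenyl-4-oxo-4H-1,3-dioxin-6-yl]methyl}-2,3-dihydro-4H-pyran-4-one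
Product: 22 (RS)-5,7-dihydroxy-3-[4-methoxy-2-(methoxymethoxy)-5-(3-methylbut-2-en-1-yl)phenyl]-6-(3-methylbut-2-en-1-yl)chroman-4-one, via acylketene 20 (not isolated), via cyclohexadienone 21 (not isolated)
Conditions: PhMe (0.005 M), 4 Å molecular sieves, 110 °C, argon
Reagents that add atoms: none
Why: Proposed new method: heating the 1,3-dioxin-4-one to about 110 °C sets off the well-known retro-hetero-Diels–Alder loss of acetone to acylketene 20, and enolisation of its C7 ketone toward the doubly activated C8 methylene gives a (Z)-dienylketene O=C5=C6–C7(OH)=C8–C8a=C4a whose ends, the electrophilic ketene carbon C5 and the nucleophilic enol-ether β-carbon C4a, join by a thermal disrotatory six-electron electrocyclisation (or its polar equivalent, C-acylation of the vinylogous ester) to dienone 21, which aromatises by tautomerisation of the C4a–H flanked by two carbonyls. The closest known reactions are the thermolysis of keto-dioxinones to acylketenes followed by aromatisation to resorcylates, where the ring is closed by an aldol step instead, and the closing step of cyclobutenone-based benzannulations, where a dienylketene electrocyclises to a phenol. Ring A is thus closed as a six-membered carbocycle by six-electron electrocyclisation with the ketene C=C inside the new ring and the inside position at C4a occupied only by hydrogen. No stereocentre is formed, and C3, which is labile throughout, stays racemic. The step needs C-acylation at C4a to outrun ketene dimerisation, capture by water or by the phenols of the product, and the aldol mode from C6 to the C4 carbonyl; dilution and dry toluene deal with the first two, while the aldol adduct cannot aromatise at the fully substituted prenyl-bearing C6 and the C4 carbonyl is a deactivated vinylogous ester. Because O1–C8a was fixed in ring C before the ketene is released, only the 6-prenyl isomer can arise, and the MOM ether and both prenyl groups are inert to neutral thermolysis.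

Step 15
Reactants: 22 (RS)-5,7-dihydroxy-3-Ar-6-prenylchroman-4-one
Product: 23 (RS)-5,7-dihydroxy-3-[2-hydroxy-4-methoxy-5-(3-methylbut-2-en-1-yl)phenyl]-6-(3-methylbut-2-en-1-yl)chroman-4-one (racemic target)
Conditions: HCl (2 M, aq.), MeOH, rt → 40 °C
Reagents that add atoms: none
Why: Acid-catalysed acetal exchange with methanol removes the aryl MOM ether under conditions commonly used on ortho-prenyl phenols, and it is done on the racemate so that acid-promoted enolisation at C3 costs nothing.

Step 16
Reactants: 23 racemic target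
Product: 24 3-[4-methoxy-5-(3-methylbut-2-en-1-yl)-2-(trimethylsilyloxy)phenyl]-6-(3-methylbut-2-en-1-yl)-4,5,7-tris(trimethylsilyloxy)-2H-chromene (achiral)
Conditions: Me3SiOTf (5 equiv), Et3N (7 equiv), CH2Cl2, 0 °C → rt; pentane, filtration, used crude
Reagents that add atoms: trimethylsilyl trifluoromethanesulfonate, C[Si](C)(C)OS(=O)(=O)C(F)(F)F
Why: Silyl triflate and amine silylate the three phenols and convert the C4 ketone by soft enolisation into its silyl enol ether, which can only form toward C3 and so erases the stereocentre in a single planar, ring-fixed enol ether.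

Step 17
Reactants: 24 tetrakis(trimethylsilyl) enol ether
Product: 26 (3S)-5,7-dihydroxy-3-[2-hydroxy-4-methoxy-5-(3-methylbut-2-en-1-yl)phenyl]-6-(3-methylbut-2-en-1-yl)chroman-4-one (target), via tris-silyl ketone 25 (not isolated)
Conditions: 3,3'-bis(2,4,6-triisopropylphenyl)-1,1'-binaphthyl-2,2'-diyl N-triflylthiophosphoramide (5 mol %) of the handedness that delivers (3S), PhOH (1.1 equiv), PhMe, −20 °C; then MeOH, citric acid, 0 °C
Reagents that add atoms: none
Why: Brønsted-acid-catalysed enantioselective protonation of a silyl enol ether of an α-aryl cyclic ketone: the chiral acid delivers the proton to one face of C3 within a tight ion pair, the ortho-silyloxyaryl group at C3 serving as the steric marker, phenol returns the proton to the catalyst and takes the silyl group, and cold buffered methanolysis then strips the three aryl silyl ethers without enolising the α-aryl ketone.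

**Compound list**
1 | 2,2,6-trimethyl-4H-1,3-dioxin-4-one | CC1=CC(=O)OC(C)(C)O1 | starting material
2 | 5-iodo-2,2,6-trimethyl-4H-1,3-dioxin-4-one | CC1=C(I)C(=O)OC(C)(C)O1 | intermediate
3 | 1-bromo-3-methylbut-2-ene (prenyl bromide) | CC(C)=CCBr | starting material
4 | (3-methylbut-2-en-1-yl)zinc bromide (prenylzinc bromide, stock solution in THF) | CC(C)=CC[Zn]Br | intermediate
5 | 2,2,6-trimethyl-5-(3-methylbut-2-en-1-yl)-4H-1,3-dioxin-4-one | CC1=C(CC=C(C)C)C(=O)OC(C)(C)O1 | intermediate
6 | 2,2-dimethyl-5-(3-methylbut-2-en-1-yl)-6-(2-oxopropyl)-4H-1,3-dioxin-4-one | CC(=O)CC1=C(CC=C(C)C)C(=O)OC(C)(C)O1 | intermediate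
7 | 4-bromo-3-methoxyphenol | COc1cc(O)ccc1Br | starting material
8 | 4-bromo-2-iodo-5-methoxyphenol | COc1cc(O)c(I)cc1Br | intermediate
9 | 1-bromo-5-iodo-2-methoxy-4-(methoxymethoxy)benzene | COCOc1cc(OC)c(Br)cc1I | intermediate
10 | ethyl bromoacetate | CCOC(=O)CBr | starting material
11 | (2-ethoxy-2-oxoethyl)zinc bromide (not isolated) | CCOC(=O)C[Zn]Br | intermediate
12 | ethyl 2-[5-bromo-4-methoxy-2-(methoxymethoxy)phenyl]acetate | CCOC(=O)Cc1cc(Br)c(OC)cc1OCOC | intermediate
13 | ethyl 2-[4-methoxy-2-(methoxymethoxy)-5-(3-methylbut-2-en-1-yl)phenyl]acetate | CCOC(=O)Cc1cc(CC=C(C)C)c(OC)cc1OCOC | intermediate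
14 | ethyl (RS)-3-hydroxy-2-[4-methoxy-2-(methoxymethoxy)-5-(3-methylbut-2-en-1-yl)phenyl]propanoate | CCOC(=O)C(CO)c1cc(CC=C(C)C)c(OC)cc1OCOC | intermediate
15 | ethyl (RS)-3-(tert-butyldimethylsilyloxy)-2-[4-methoxy-2-(methoxymethoxy)-5-(3-methylbut-2-en-1-yl)phenyl]propanoate | CCOC(=O)C(CO[Si](C)(C)C(C)(C)C)c1cc(CC=C(C)C)c(OC)cc1OCOC | intermediate
16 | (RS)-3-(tert-butyldimethylsilyloxy)-N-methoxy-N-methyl-2-[4-methoxy-2-(methoxymethoxy)-5-(3-methylbut-2-en-1-yl)phenyl]propanamide | CON(C)C(=O)C(CO[Si](C)(C)C(C)(C)C)c1cc(CC=C(C)C)c(OC)cc1OCOC | intermediate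
17 | (RS)-6-[6-(tert-butyldimethylsilyloxy)-2,4-dioxo-5-Ar-hexyl]-2,2-dimethyl-5-(3-methylbut-2-en-1-yl)-4H-1,3-dioxin-4-one | O=C1OC(C)(C)OC(CC(=O)CC(=O)C(CO[Si](C)(C)C(C)(C)C)c2cc(CC=C(C)C)c(OC)cc2OCOC)=C1CC=C(C)C | intermediate
18 | (RS)-6-[6-hydroxy-2,4-dioxo-5-Ar-hexyl]-2,2-dimethyl-5-(3-methylbut-2-en-1-yl)-4H-1,3-dioxin-4-one (not isolated) | O=C1OC(C)(C)OC(CC(=O)CC(=O)C(CO)c2cc(CC=C(C)C)c(OC)cc2OCOC)=C1CC=C(C)C | intermediate
19 | (RS)-3-Ar-6-{[2,2-dimethyl-5-(3-methylbut-2-en-1-yl)-4-oxo-4H-1,3-dioxin-6-yl]methyl}-2,3-dihydro-4H-pyran-4-one | COc1cc(OCOC)c(C2COC(CC3=C(CC=C(C)C)C(=O)OC(C)(C)O3)=CC2=O)cc1CC=C(C)C | intermediate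
20 | acylketene: (RS)-2-(3-methylbut-2-en-1-yl)-4-(3-Ar-4-oxo-3,4-dihydro-2H-pyran-6-yl)buta-1-ene-1,3-dione (not isolated) | O=C=C(CC=C(C)C)C(=O)CC1=CC(=O)C(c2cc(CC=C(C)C)c(OC)cc2OCOC)CO1 | intermediate
21 | 7-hydroxy-3-Ar-6-(3-methylbut-2-en-1-yl)-2,3-dihydro-4aH-chromene-4,5-dione, mixture of diastereomers (not isolated) | COc1cc(OCOC)c(C2COC3=CC(O)=C(CC=C(C)C)C(=O)C3C2=O)cc1CC=C(C)C | intermediate
22 | (RS)-5,7-dihydroxy-3-[4-methoxy-2-(methoxymethoxy)-5-(3-methylbut-2-en-1-yl)phenyl]-6-(3-methylbut-2-en-1-yl)chroman-4-one | COc1cc(OCOC)c(C2COc3cc(O)c(CC=C(C)C)c(O)c3C2=O)cc1CC=C(C)C | intermediate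
23 | (RS)-5,7-dihydroxy-3-[2-hydroxy-4-methoxy-5-(3-methylbut-2-en-1-yl)phenyl]-6-(3-methylbut-2-en-1-yl)chroman-4-one | COc1cc(O)c(C2COc3cc(O)c(CC=C(C)C)c(O)c3C2=O)cc1CC=C(C)C | intermediate
24 | 3-[4-methoxy-5-(3-methylbut-2-en-1-yl)-2-(trimethylsilyloxy)phenyl]-6-(3-methylbut-2-en-1-yl)-4,5,7-tris(trimethylsilyloxy)-2H-chromene | COc1cc(O[Si](C)(C)C)c(C2=C(O[Si](C)(C)C)c3c(O[Si](C)(C)C)c(CC=C(C)C)c(O[Si](C)(C)C)cc3OC2)cc1CC=C(C)C | intermediate
25 | (3S)-3-[4-methoxy-5-(3-methylbut-2-en-1-yl)-2-(trimethylsilyloxy)phenyl]-6-(3-methylbut-2-en-1-yl)-5,7-bis(trimethylsilyloxy)chroman-4-one (not isolated) | COc1cc(O[Si](C)(C)C)c([C@H]2COc3cc(O[Si](C)(C)C)c(CC=C(C)C)c(O[Si](C)(C)C)c3C2=O)cc1CC=C(C)C | intermediate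
26 | (3S)-5,7-dihydroxy-3-[2-hydroxy-4-methoxy-5-(3-methylbut-2-en-1-yl)phenyl]-6-(3-methylbut-2-en-1-yl)chroman-4-one | COc1cc(O)c([C@H]2COc3cc(O)c(CC=C(C)C)c(O)c3C2=O)cc1CC=C(C)C | target

**Step count and risks**
Total steps: 17. Longest linear sequence: 13 steps (steps 5–17, from 7 to 26). The dioxinone branch (steps 1, 3 and 4) joins at step 12, and the zinc reagent of step 2 enters at steps 3 and 8.

Steps most likely to fail:

1. Step 14. The acylketene may be used up by dimerisation, by recombination with acetone or by capture with the phenols of the product before C8 tautomerises, or the closure onto the weakly nucleophilic vinylogous-ester carbon may be too slow.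
Fallback (known chemistry; sets out from 14 and comes back at 23): ring A is taken from phloroglucinol and closed by Friedel–Crafts acylation onto a symmetric phenol. Phloroglucinol is bis-protected (MOMCl, i-Pr2NEt, CH2Cl2) to 3,5-bis(methoxymethoxy)phenol F1 and silylated (i-Pr3SiCl, imidazole) to [3,5-bis(methoxymethoxy)phenoxy]triisopropylsilane F2. Lithiation between the two MOM ethers (n-BuLi, THF, 0 °C), transmetalation (CuBr·SMe2) and alkylation with 3 give the 4-prenyl silyl ether F3, and Bu4NF gives 3,5-bis(methoxymethoxy)-4-(3-methylbut-2-en-1-yl)phenol F4, whose two positions ortho to the hydroxyl are equivalent. Ester 14 is dehydrated (MsCl, Et3N, then DBU) to ethyl 2-Ar-prop-2-enoate F5. Oxa-Michael addition of F4 (Cs2CO3 cat., MeCN) gives ethyl (RS)-3-aryloxy-2-Ar-propanoate F6, and Me3SnOH (ClCH2CH2Cl, 70 °C) gives the acid F7. Intramolecular Friedel–Crafts acylation ((CF3CO)2O, CH2Cl2, 0 °C) closes ring C onto either equivalent ortho position, so the prenyl group necessarily ends on C6 of (RS)-5,7-bis(methoxymethoxy)-3-Ar-6-prenylchroman-4-one F8. HCl/MeOH as in step 15 then removes the three MOM groups to give 23.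

2. Step 17. Facial discrimination in proton delivery to a crowded, electron-rich tetrasilyl enol ether may be poor, uncatalysed protonation by phenol may compete, and the enantiomeric purity may erode by enolisation during desilylation.
Fallback (sets out from 23 and comes back at 26): racemate 23 is resolved by preparative chromatography on a chiral stationary phase (amylose tris(3,5-dimethylphenylcarbamate), CO2/MeOH), which gives 26 and its (3R)-enantiomer F9. F9 is racemised through the C3 enolate with catalytic DBU in THF back to 23 and recycled.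

3. Step 12. The dianion may deprotonate the hindered Weinreb amide at its benzylic α-carbon, which leads to β-elimination of silanolate and to Michael by-products, and acylation of the α-branched amide may be slow.
Fallback (sets out from 16 and 6 and comes back at 17): amide 16 is reduced (i-Bu2AlH, THF, −78 °C) to (RS)-3-(tert-butyldimethylsilyloxy)-2-Ar-propanal F10. The much faster aldol addition of the dianion of 6 (LiN(i-Pr)2, THF, −78 °C) gives the β-hydroxy ketone F11 as a mixture of diastereomers, and Dess–Martin periodinane with NaHCO3 in CH2Cl2 oxidises it to 17.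

**Further compounds**
F1 | step 14 | 3,5-bis(methoxymethoxy)phenol | COCOc1cc(O)cc(OCOC)c1
F2 | step 14 | [3,5-bis(methoxymethoxy)phenoxy]triisopropylsilane | COCOc1cc(O[Si](C(C)C)(C(C)C)C(C)C)cc(OCOC)c1
F3 | step 14 | [3,5-bis(methoxymethoxy)-4-(3-methylbut-2-en-1-yl)phenoxy]triisopropylsilane | COCOc1cc(O[Si](C(C)C)(C(C)C)C(C)C)cc(OCOC)c1CC=C(C)C
F4 | step 14 | 3,5-bis(methoxymethoxy)-4-(3-methylbut-2-en-1-yl)phenol | COCOc1cc(O)cc(OCOC)c1CC=C(C)C
F5 | step 14 | ethyl 2-[4-methoxy-2-(methoxymethoxy)-5-(3-methylbut-2-en-1-yl)phenyl]prop-2-enoate | CCOC(=O)C(=C)c1cc(CC=C(C)C)c(OC)cc1OCOC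
F6 | step 14 | ethyl (RS)-3-[3,5-bis(methoxymethoxy)-4-(3-methylbut-2-en-1-yl)phenoxy]-2-[4-methoxy-2-(methoxymethoxy)-5-(3-methylbut-2-en-1-yl)phenyl]propanoate | CCOC(=O)C(COc1cc(OCOC)c(CC=C(C)C)c(OCOC)c1)c1cc(CC=C(C)C)c(OC)cc1OCOC
F7 | step 14 | (RS)-3-[3,5-bis(methoxymethoxy)-4-(3-methylbut-2-en-1-yl)phenoxy]-2-[4-methoxy-2-(methoxymethoxy)-5-(3-methylbut-2-en-1-yl)phenyl]propanoic acid | OC(=O)C(COc1cc(OCOC)c(CC=C(C)C)c(OCOC)c1)c1cc(CC=C(C)C)c(OC)cc1OCOC
F8 | step 14 | (RS)-5,7-bis(methoxymethoxy)-3-[4-methoxy-2-(methoxymethoxy)-5-(3-methylbut-2-en-1-yl)phenyl]-6-(3-methylbut-2-en-1-yl)chroman-4-one | COCOc1cc2OCC(c3cc(CC=C(C)C)c(OC)cc3OCOC)C(=O)c2c(OCOC)c1CC=C(C)C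
F9 | step 17 | (3R)-5,7-dihydroxy-3-[2-hydroxy-4-methoxy-5-(3-methylbut-2-en-1-yl)phenyl]-6-(3-methylbut-2-en-1-yl)chroman-4-one | COc1cc(O)c([C@@H]2COc3cc(O)c(CC=C(C)C)c(O)c3C2=O)cc1CC=C(C)C
F10 | step 12 | (RS)-3-(tert-butyldimethylsilyloxy)-2-[4-methoxy-2-(methoxymethoxy)-5-(3-methylbut-2-en-1-yl)phenyl]propanal | O=CC(CO[Si](C)(C)C(C)(C)C)c1cc(CC=C(C)C)c(OC)cc1OCOC
F11 | step 12 | 6-[6-(tert-butyldimethylsilyloxy)-4-hydroxy-2-oxo-5-Ar-hexyl]-2,2-dimethyl-5-(3-methylbut-2-en-1-yl)-4H-1,3-dioxin-4-one, mixture of diastereomers | O=C1OC(C)(C)OC(CC(=O)CC(O)C(CO[Si](C)(C)C(C)(C)C)c2cc(CC=C(C)C)c(OC)cc2OCOC)=C1CC=C(C)C
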